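Remark on the chemistry: atom mapping of the benzannulation (1,2-shift, [2+2], ring opening, ring closure) confirms the constitution of 6, 10 and 15 as used below, so no structure is changed. What is redesigned is the access to 6: diazo transfer to a methyl ketone replaces a diazoalkane acylation.

## Structural features

The target is a linear tridepside: three benzene rings (A, B, C) joined by two aryl ester bonds, from the carboxyl carbon on C1 of ring A to O4 of ring B and from the carboxyl carbon on C1 of ring B to O4 of ring C. Ring A is a 4-hydroxy-2,3-dimethoxy-6-methylbenzoyl unit; rings B and C are both orsellinic acid units (2-hydroxy, 4-oxy, 6-methyl), and ring C ends in a free carboxylic acid. There is no stereocentre and no stereogenic double bond, so no stereocentres stand next to each other and all selectivity is regiochemical or chemoselective. The fragile parts are the two aryl esters (cleaved or transacylated by bases, nucleophiles and free phenoxides), the beta-resorcylic acid of ring C (prone to decarboxylation on heating) and the electron-rich phenols. The real difficulty is telling the oxygens apart: on rings B and C the 4-oxygen must be acylated while the 2-hydroxyl stays free, on ring A one of three contiguous oxygens must stay free, and each ester comes from a benzoic acid with two ortho substituents. The key step uses the fact that ring C is a resorcinol whose C2 hydroxyl can come from a ketene carbonyl and whose C4 oxygen can come from the oxygen-bearing carbon of an ynol ether, with C1 (carboxyl) and C6 (methyl) supplied by a diazo enone; ring C is thus built from two acyclic pieces with O2 free and O4 silylated from the start.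

## Logic of the disconnections

33 to 32: the three O–CH2Ph bonds are cut (ether on O4 of ring A, ether on O2 of ring B, ester on the ring C carboxyl). The free acid and phenols make the finished molecule fragile, so they appear only in the last step and every earlier intermediate is neutral. The forward step must be neutral and leave both aryl esters alone, which hydrogenolysis does.

32 to 30 and 17: the ester bond between the ring B carbonyl carbon and O4 of ring C is cut. This is the most convergent cut, giving a two-ring acid and a one-ring phenol. The forward acylation must cope with a di-ortho-substituted acid (hence the chloride 31) and must choose O4 of 17 over O2; the hydrogen bond from O2–H to the ester carbonyl provides that.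

17 to 15: the C3–Si and O4–Si bonds of ring C are restored. 17 is the simplest nucleophile for the coupling, and 15 is the direct product of the ring construction. The forward step needs an acid strong enough for ipso-protonation at C3 and fluoride for O4, without touching the benzyl ester.

15 to 6 and 10: ring C is taken apart at C2–C3, C4–C5 and C1–C2 (the 1,2-shift that precedes these also makes C5–C6). The cut is made here because the two oxygens then arrive differentiated, methyl and carboxyl come in on one piece, and no aromatic substitution is needed. One arene becomes two acyclic compounds. The forward step must generate the ketene without harming the ynol ether, must give one regiochemistry in the [2+2] addition, and must keep the enoate geometry under irradiation.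

6 to 3, then 3 to 1 and 2: the C=N2 unit is removed to leave a methyl ketone (diazo transfer), and the C2=C3 double bond is cut by olefination. Acylation of a diazoalkane by an acid chloride was set aside because the diazoalkane is hazardous and adds as a 1,3-dipole to such an electron-poor double bond. The gain is two steps from two catalogue compounds. The demands are an E olefin, mono-olefination of the diketone, and kinetic enolisation of a Michael acceptor without self-addition.

10 to 7: the C(sp)–O and O–Si bonds are cut, so oxygen is placed on the terminal alkyne carbon and then silylated. The forward step must silylate the ynolate on oxygen, not carbon.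

30 to 29, then 29 to 27: the allyl–oxygen bond is cut first, then the two benzyl–oxygen bonds, with the silyl group returning to O4 of ring A. The allyl ester is removable beside benzyl ethers and aryl esters. The silyl-to-benzyl exchange on ring A is merged with the benzylation of O2 of ring B that chloride 31 needs anyway, so the silyl group costs no separate deprotection. The forward step must not cleave the aryl ester between the rings.

27 to 23 and 25: the ester bond between the ring A carbonyl carbon and O4 of ring B is cut, giving two single-ring pieces. The demands are the same O4-over-O2 selectivity and acylation by the hindered chloride 26.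

25 to 24: the allyl–oxygen bond is cut; 24 is a catalogue compound. Only the carboxylate may be alkylated.

23 to 21, 21 to 20, 20 to 18: the C1–CO2H bond of ring A is cut. That carbon lies between methoxy and methyl and is the only position a methoxy group can direct metalation to once the other free position is screened by a bulky silyl ether. The O–Si bond is cut next, and the methyl group is traced back to the aldehyde carbon of 18. All three oxygens of ring A, with the right one free, are already present in 18. The forward metalation must occur ortho to methoxy and not at the methyl group or next to the silyloxy group.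

## Other disconnections considered

Alternative 1: The cut removes from ring A both the C6–CH3 bond and the C1–CO2H bond at once. Forward, (5-chloro-2,3-dimethoxyphenoxy)triisopropylsilane A2 would be lithiated between chlorine and methoxy and would lose chloride to give the aryne A3. A methyl Grignard reagent would add at C6, the carbon remote from the C2 methoxy group, and the aryl–metal bond left at C1 would be carboxylated to the acid A1.
- In its favour: two C–C bonds are made in one flask, which is better than step 8 (one bond). The regiochemistry rests on the inductive effect of a neighbouring methoxy group and is about as reliable as the directed metalation of step 8. A1 has the same constitution as 23, so everything downstream is identical and on that score the two plans are equal.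
- Against it here: A2 is not a catalogue compound and would need several steps, whereas 18 already carries the methyl carbon as its aldehyde. The base used for metalation can itself add to A3, and the aryne offers more side paths than a simple aryllithium.
- Comparison: three steps from 18 stand against one step plus the preparation of A2, so the chosen plan should be shorter overall. The alternative concerns ring A only and could be combined with the benzannulation of ring C rather than replace it.

Alternative 2: The cut opens ring A at C1–C6 and C3–C4, back to methyl 4-methoxy-3-oxobutanoate A5 and methyl (E)-but-2-enoate A6. Forward, an alkoxide base would bring about Michael addition of the active methylene of A5 to A6, then Dieckmann closure from the methoxy-bearing carbon onto the crotonate ester, to give the cyclohexanedione A4. Dehydrogenation would give methyl 2,4-dihydroxy-3-methoxy-6-methylbenzoate A7.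
- In its favour: cheap acyclic materials, no cryogenic organometallic step, and a substitution pattern fixed by connectivity. On regiochemical certainty for ring A it is better than step 8.
- Against it here: an oxidative aromatisation is needed, and A7 has O2 and O4 both free. O4 would have to be benzylated selectively, O2 methylated, and a di-ortho-substituted methyl ester hydrolysed, which is slow.
- Comparison: about six steps to a usable ring A acid against three in the chosen plan. Mechanistically both rest on classical carbanion chemistry and are equal in that respect. The chosen plan is better in that the free oxygen of ring A is never in doubt, because it is the phenol of 18.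

Alternative 3: The cut takes ring B apart at C1–C2 and C5–C6. Forward, 1,3-bis(trimethylsilyloxy)cyclohexa-1,3-diene A9 would add to the but-2-ynoate A10 of a ring C phenol. The bridged adduct A11 would lose its saturated two-carbon bridge by cycloreversion, and desilylation would give the two-ring ester A8.
- In its favour: the ester between rings B and C would be made as an unhindered alkynoate before ring B exists. That is better than step 13, which must acylate with a di-ortho-substituted aroyl chloride. The orientation set by the 1,3-dioxygenated diene is dependable. Ring B would emerge with O4 free and O2 hydrogen-bonded, the same differentiation the chosen plan relies on, so the two are equal there.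
- Against it here: ring B is the catalogue compound 24, so building it spends steps on a ring that can be bought. A10 needs a ring C partner with O2 benzylated and O4 free, which costs protecting-group steps that 17 avoids. The cycloaddition and cycloreversion need strong heating of an aryl alkynoate, an activated ester, with a moisture-sensitive diene.
- Comparison: the step count would be about the same or higher, and the thermal stage carries more risk than the acid chloride couplings of steps 10 and 13.

Key step: step 4

## Route

Step 1
Reactants: 1 butane-2,3-dione; 2 benzyl (triphenylphosphoranylidene)acetate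
Product: 3 benzyl (2E)-3-methyl-4-oxopent-2-enoate
Conditions: 1 (3 equiv), CH2Cl2, rt
Reagents that add atoms: none
Why: Wittig olefination with an ester-stabilised ylide; one carbonyl of the 1,2-diketone reacts (the enone product is far less electrophilic and 1 is in excess), and the reversible addition typical of stabilised ylides should place the ester trans to the acetyl group, any Z isomer being removed by chromatography.

Step 2
Reactants: 3 benzyl (2E)-3-methyl-4-oxopent-2-enoate
Product: 6 benzyl (2E)-5-diazo-3-methyl-4-oxopent-2-enoate, via lithium enolate 4 (not isolated), via trifluoroacetyl ketone 5 (not isolated)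
Conditions: LiN(SiMe3)2, THF, −78 °C; CF3CO2CH2CF3, −78 °C; aq. HCl work-up; then 4-AcNHC6H4SO2N3, Et3N, H2O, MeCN, rt
Reagents that add atoms: 4-acetamidobenzenesulfonyl azide, CC(=O)Nc1ccc(cc1)S(=O)(=O)N=[N+]=[N-]
Why: Detrifluoroacetylative diazo transfer (a Regitz-type transfer to an activated ketone); kinetic deprotonation of the acetyl methyl group and Claisen acylation give 5, and the sulfonyl azide then delivers N2 to C5 with loss of the trifluoroacetyl group as the N-acylsulfonamide, so no diazoalkane is handled and the electron-poor C2=C3 bond never meets a reactive 1,3-dipole.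

Step 3
Reactants: 7 ethynyltrimethylsilane
Product: 10 triisopropyl{[(trimethylsilyl)ethynyl]oxy}silane, via lithium acetylide 8 (not isolated), via lithium ynolate 9 (not isolated)
Conditions: n-BuLi, THF, −78 °C; t-BuOOLi (from t-BuOOH and LiN(SiMe3)2), −78 to 0 °C; i-Pr3SiOTf, −78 °C to rt
Reagents that add atoms: tert-butyl hydroperoxide, CC(C)(C)OO; triisopropylsilyl trifluoromethanesulfonate, CC(C)[Si](OS(=O)(=O)C(F)(F)F)(C(C)C)C(C)C
Why: Electrophilic oxygenation of a lithium acetylide by the lithium peroxide gives the ynolate, and the bulky silyl triflate should react at oxygen because the carbon terminus already carries a trimethylsilyl group and a triisopropylsilyl group is too large for C-silylation (O-silylation of ynolates to siloxyalkynes).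

Step 4
Reactants: 6 benzyl (2E)-5-diazo-3-methyl-4-oxopent-2-enoate; 10 triisopropyl{[(trimethylsilyl)ethynyl]oxy}silane
Product: 15 benzyl 2-hydroxy-6-methyl-4-(triisopropylsilyloxy)-3-(trimethylsilyl)benzoate, via vinylketene 11 (not isolated), via vinylcyclobutenone 12 (not isolated), via dienylketene 13 (not isolated), via cyclohexadienone 14 (not isolated)
Conditions: hν (350 nm, Pyrex), 10 (1.3 equiv), ClCH2CH2Cl, rt; then 80 °C
Reagents that add atoms: none
Why: This is the Danheiser benzannulation in its diazo ketone and siloxyalkyne form: irradiation of 6 triggers a photochemical Wolff rearrangement in which the alkenyl group shifts to the diazo carbon with its E geometry intact, giving vinylketene 11. 11 adds [2+2] to the electron-rich triple bond of 10, the silicon-bearing carbon bonding to the ketene carbonyl carbon (new C2–C3) and the oxygen-bearing carbon to the ketene alpha carbon (new C4–C5), which gives 12. On warming, 12 opens by four-electron conrotatory cleavage of its C(=O)–CH bond to dienylketene 13, and reversible opening should funnel material into the isomer with the ketene and the butenoate arm cis. Ring C is then closed by thermal six-electron disrotatory electrocyclisation between the ketene carbon and the ester-bearing alkene terminus (new C1–C2) to give 14, which tautomerises to phenol 15. No stereocentre is created that survives, since the sp3 carbons of 12 and 14 are erased by ring opening and by aromatisation. The selectivity needed is the regiochemistry of the [2+2] step, and it is secured by the polarisation of the ynol ether: the carbon beta to oxygen is the nucleophile, and the positive charge developing at the oxygen-bearing carbon is stabilised by oxygen and by the beta silicon, so the silyloxy carbon ends meta to the new hydroxyl. The E geometry keeps the ester carbonyl away from the ketene, which rules out closure to a 2-pyranone and puts hydrogen rather than the ester on the inside of the closing terminus, and long-wavelength light addresses the diazo ketone while sparing the enoate and the benzyl ester. The new hydroxyl of 15 is hydrogen-bonded to the ester and flanked by silicon, which should protect it from acylation by unreacted ketene.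

Step 5
Reactants: 15 benzyl 2-hydroxy-6-methyl-4-(triisopropylsilyloxy)-3-(trimethylsilyl)benzoate
Product: 17 benzyl 2,4-dihydroxy-6-methylbenzoate, via silyl ether 16 (not isolated)
Conditions: CF3CO2H, CH2Cl2, 0 °C to rt; evaporate; Bu4NF, AcOH, THF, 0 °C
Reagents that add atoms: none
Why: Ipso-protodesilylation of an arylsilane whose silicon sits between two oxygen-bearing carbons (electrophilic substitution by a proton at a doubly activated position), then fluoride cleavage of the aryl silyl ether; acetic acid buffers the phenoxide so that the benzyl ester is not attacked.

Step 6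
Reactants: 18 3-hydroxy-4,5-dimethoxybenzaldehyde
Product: 20 2,3-dimethoxy-5-methylphenol, via benzylic alcohol 19 (not isolated)
Conditions: H2 (3 atm), Pd/C, AcOH, 50 °C
Reagents that add atoms: none
Why: Catalytic hydrogenation of an electron-rich aromatic aldehyde in acetic acid passes through the benzylic alcohol, whose C–O bond is hydrogenolysed to the methyl group; the phenol and methoxy groups are inert.

Step 7
Reactants: 20 2,3-dimethoxy-5-methylphenol
Product: 21 (2,3-dimethoxy-5-methylphenoxy)triisopropylsilane
Conditions: i-Pr3SiCl, imidazole, DMF, rt
Reagents that add atoms: chlorotriisopropylsilane, CC(C)[Si](Cl)(C(C)C)C(C)C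
Why: Standard silylation of a phenol; the triisopropylsilyl ether is chosen because it withstands alkyllithium reagents, does not direct metalation and shields the ring position beside it.

Step 8
Reactants: 21 (2,3-dimethoxy-5-methylphenoxy)triisopropylsilane
Product: 23 2,3-dimethoxy-6-methyl-4-(triisopropylsilyloxy)benzoic acid, via aryllithium 22 (not isolated)
Conditions: n-BuLi, TMEDA, Et2O, 0 °C to rt; CO2, −78 °C; cold 1 M HCl
Reagents that add atoms: carbon dioxide, O=C=O
Why: Directed ortho-metalation: the only ring hydrogen beside a methoxy group is the one between methoxy and methyl, the other ring hydrogen is flanked by the bulky non-coordinating silyloxy group, and the methyl group is not ortho to any directing group, so carboxylation of 22 places the carboxyl para to the silyloxy group as ring A requires.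

Step 9
Reactants: 24 2,4-dihydroxy-6-methylbenzoic acid (orsellinic acid)
Product: 25 prop-2-en-1-yl 2,4-dihydroxy-6-methylbenzoate
Conditions: allyl bromide, KHCO3, DMF, rt
Reagents that add atoms: allyl bromide, C=CCBr
Why: Chemoselective O-alkylation of the carboxylate; hydrogencarbonate ionises only the carboxylic acid, so the phenols are not allylated, and room temperature avoids decarboxylation of this beta-resorcylic acid.

Step 10
Reactants: 23 2,3-dimethoxy-6-methyl-4-(triisopropylsilyloxy)benzoic acid; 25 prop-2-en-1-yl 2,4-dihydroxy-6-methylbenzoate
Product: 27 prop-2-en-1-yl 4-{[2,3-dimethoxy-6-methyl-4-(triisopropylsilyloxy)benzoyl]oxy}-2-hydroxy-6-methylbenzoate, via acid chloride 26 (not isolated)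
Conditions: (COCl)2, DMF (cat.), CH2Cl2, 0 °C to rt; evaporate; 25, Et3N, DMAP (cat.), CH2Cl2, 0 °C to rt
Reagents that add atoms: none
Why: Aroyl chloride formation followed by DMAP-catalysed acylation of a phenol; the 2-hydroxyl of 25 is locked in a hydrogen bond to the ester carbonyl and is much less acidic and nucleophilic than the 4-hydroxyl, which alone should be acylated (the usual selectivity of depside synthesis).

Step 11
Reactants: 27 prop-2-en-1-yl 4-{[2,3-dimethoxy-6-methyl-4-(triisopropylsilyloxy)benzoyl]oxy}-2-hydroxy-6-methylbenzoate
Product: 29 prop-2-en-1-yl 2-(benzyloxy)-4-{[4-(benzyloxy)-2,3-dimethoxy-6-methylbenzoyl]oxy}-6-methylbenzoate, via diphenol 28 (not isolated)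
Conditions: CsF, K2CO3, BnBr, DMF, rt to 40 °C
Reagents that add atoms: benzyl bromide, BrCc1ccccc1
Why: One-pot fluoride desilylation and Williamson benzylation: fluoride frees the ring A phenoxide, which is benzylated at once, and carbonate ionises the chelated ring B hydroxyl for benzylation; the ester between the rings is a di-ortho-substituted benzoate and should resist fluoride and phenoxide.

Step 12
Reactants: 29 prop-2-en-1-yl 2-(benzyloxy)-4-{[4-(benzyloxy)-2,3-dimethoxy-6-methylbenzoyl]oxy}-6-methylbenzoate
Product: 30 2-(benzyloxy)-4-{[4-(benzyloxy)-2,3-dimethoxy-6-methylbenzoyl]oxy}-6-methylbenzoic acid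
Conditions: Pd(PPh3)4 (cat.), PhNHMe, THF, rt
Reagents that add atoms: none
Why: Allyl ester cleavage by zerovalent palladium (Tsuji–Trost deallylation) with N-methylaniline as allyl acceptor; the reaction occurs at the allyl carbon, so the hindered carbonyl is no obstacle, and benzyl ethers and the aryl ester are inert.

Step 13
Reactants: 30 2-(benzyloxy)-4-{[4-(benzyloxy)-2,3-dimethoxy-6-methylbenzoyl]oxy}-6-methylbenzoic acid; 17 benzyl 2,4-dihydroxy-6-methylbenzoate
Product: 32 benzyl 4-{[2-(benzyloxy)-4-{[4-(benzyloxy)-2,3-dimethoxy-6-methylbenzoyl]oxy}-6-methylbenzoyl]oxy}-2-hydroxy-6-methylbenzoate, via acid chloride 31 (not isolated)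
Conditions: (COCl)2, DMF (cat.), CH2Cl2, 0 °C to rt; evaporate; 17, Et3N, DMAP (cat.), CH2Cl2, 0 °C to rt
Reagents that add atoms: none
Why: The same acid chloride and DMAP acylation as in step 10; with both hydroxyls of the acid component benzylated the chloride cannot self-condense, and 17 should react only at its free, non-chelated 4-hydroxyl.

Step 14
Reactants: 32 benzyl 4-{[2-(benzyloxy)-4-{[4-(benzyloxy)-2,3-dimethoxy-6-methylbenzoyl]oxy}-6-methylbenzoyl]oxy}-2-hydroxy-6-methylbenzoate
Product: 33 2-hydroxy-4-({2-hydroxy-4-[(4-hydroxy-2,3-dimethoxy-6-methylbenzoyl)oxy]-6-methylbenzoyl}oxy)-6-methylbenzoic acid (CNP0319613.0)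
Conditions: H2 (1 atm), Pd/C, EtOAc/THF, rt
Reagents that add atoms: none
Why: Hydrogenolysis of two benzyl ethers and one benzyl ester under neutral conditions; aryl esters, methoxy groups and the arenes are untouched, and room temperature avoids decarboxylation of the liberated acid.

## Compound list

1 | butane-2,3-dione | CC(=O)C(C)=O | starting material
2 | benzyl (triphenylphosphoranylidene)acetate | O=C(OCc1ccccc1)C=P(c1ccccc1)(c1ccccc1)c1ccccc1 | starting material
3 | benzyl (2E)-3-methyl-4-oxopent-2-enoate | CC(=O)/C(C)=C/C(=O)OCc1ccccc1 | intermediate
4 | lithium (3E)-5-(benzyloxy)-3-methyl-5-oxopenta-1,3-dien-2-olate | [Li+].[O-]C(=C)/C(C)=C/C(=O)OCc1ccccc1 | intermediate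
5 | benzyl (2E)-7,7,7-trifluoro-3-methyl-4,6-dioxohept-2-enoate | O=C(CC(=O)C(F)(F)F)/C(C)=C/C(=O)OCc1ccccc1 | intermediate
6 | benzyl (2E)-5-diazo-3-methyl-4-oxopent-2-enoate | [N-]=[N+]=CC(=O)/C(C)=C/C(=O)OCc1ccccc1 | intermediate
7 | ethynyltrimethylsilane | C[Si](C)(C)C#C | starting material
8 | [(trimethylsilyl)ethynyl]lithium | [Li]C#C[Si](C)(C)C | intermediate
9 | lithium 2-(trimethylsilyl)ethynolate | [Li+].[O-]C#C[Si](C)(C)C | intermediate
10 | triisopropyl{[(trimethylsilyl)ethynyl]oxy}silane | C[Si](C)(C)C#CO[Si](C(C)C)(C(C)C)C(C)C | intermediate
11 | benzyl (2E)-3-methyl-5-oxopenta-2,4-dienoate | O=C=C/C(C)=C/C(=O)OCc1ccccc1 | intermediate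
12 | benzyl (2E)-3-[4-oxo-2-(triisopropylsilyloxy)-3-(trimethylsilyl)cyclobut-2-en-1-yl]but-2-enoate (racemic) | O=C1C([Si](C)(C)C)=C(O[Si](C(C)C)(C(C)C)C(C)C)C1/C(C)=C/C(=O)OCc1ccccc1 | intermediate
13 | benzyl (2E,4E)-3-methyl-7-oxo-5-(triisopropylsilyloxy)-6-(trimethylsilyl)hepta-2,4,6-trienoate | O=C=C([Si](C)(C)C)/C(O[Si](C(C)C)(C(C)C)C(C)C)=C\C(C)=C\C(=O)OCc1ccccc1 | intermediate
14 | benzyl 6-methyl-2-oxo-4-(triisopropylsilyloxy)-3-(trimethylsilyl)cyclohexa-3,5-diene-1-carboxylate (racemic) | O=C1C([Si](C)(C)C)=C(O[Si](C(C)C)(C(C)C)C(C)C)C=C(C)C1C(=O)OCc1ccccc1 | intermediate
15 | benzyl 2-hydroxy-6-methyl-4-(triisopropylsilyloxy)-3-(trimethylsilyl)benzoate | Cc1cc(O[Si](C(C)C)(C(C)C)C(C)C)c([Si](C)(C)C)c(O)c1C(=O)OCc1ccccc1 | intermediate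
16 | benzyl 2-hydroxy-6-methyl-4-(triisopropylsilyloxy)benzoate | Cc1cc(O[Si](C(C)C)(C(C)C)C(C)C)cc(O)c1C(=O)OCc1ccccc1 | intermediate
17 | benzyl 2,4-dihydroxy-6-methylbenzoate | Cc1cc(O)cc(O)c1C(=O)OCc1ccccc1 | intermediate
18 | 3-hydroxy-4,5-dimethoxybenzaldehyde | COc1cc(C=O)cc(O)c1OC | starting material
19 | 5-(hydroxymethyl)-2,3-dimethoxyphenol | COc1cc(CO)cc(O)c1OC | intermediate
20 | 2,3-dimethoxy-5-methylphenol | COc1cc(C)cc(O)c1OC | intermediate
21 | (2,3-dimethoxy-5-methylphenoxy)triisopropylsilane | COc1cc(C)cc(O[Si](C(C)C)(C(C)C)C(C)C)c1OC | intermediate
22 | [2,3-dimethoxy-6-methyl-4-(triisopropylsilyloxy)phenyl]lithium | COc1c([Li])c(C)cc(O[Si](C(C)C)(C(C)C)C(C)C)c1OC | intermediate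
23 | 2,3-dimethoxy-6-methyl-4-(triisopropylsilyloxy)benzoic acid | COc1c(O[Si](C(C)C)(C(C)C)C(C)C)cc(C)c(C(=O)O)c1OC | intermediate
24 | 2,4-dihydroxy-6-methylbenzoic acid (orsellinic acid) | Cc1cc(O)cc(O)c1C(=O)O | starting material
25 | prop-2-en-1-yl 2,4-dihydroxy-6-methylbenzoate | Cc1cc(O)cc(O)c1C(=O)OCC=C | intermediate
26 | 2,3-dimethoxy-6-methyl-4-(triisopropylsilyloxy)benzoyl chloride | COc1c(O[Si](C(C)C)(C(C)C)C(C)C)cc(C)c(C(=O)Cl)c1OC | intermediate
27 | prop-2-en-1-yl 4-{[2,3-dimethoxy-6-methyl-4-(triisopropylsilyloxy)benzoyl]oxy}-2-hydroxy-6-methylbenzoate | COc1c(O[Si](C(C)C)(C(C)C)C(C)C)cc(C)c(C(=O)Oc2cc(C)c(C(=O)OCC=C)c(O)c2)c1OC | intermediate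
28 | prop-2-en-1-yl 2-hydroxy-4-[(4-hydroxy-2,3-dimethoxy-6-methylbenzoyl)oxy]-6-methylbenzoate | COc1c(O)cc(C)c(C(=O)Oc2cc(C)c(C(=O)OCC=C)c(O)c2)c1OC | intermediate
29 | prop-2-en-1-yl 2-(benzyloxy)-4-{[4-(benzyloxy)-2,3-dimethoxy-6-methylbenzoyl]oxy}-6-methylbenzoate | COc1c(OCc2ccccc2)cc(C)c(C(=O)Oc2cc(C)c(C(=O)OCC=C)c(OCc3ccccc3)c2)c1OC | intermediate
30 | 2-(benzyloxy)-4-{[4-(benzyloxy)-2,3-dimethoxy-6-methylbenzoyl]oxy}-6-methylbenzoic acid | COc1c(OCc2ccccc2)cc(C)c(C(=O)Oc2cc(C)c(C(=O)O)c(OCc3ccccc3)c2)c1OC | intermediate
31 | 2-(benzyloxy)-4-{[4-(benzyloxy)-2,3-dimethoxy-6-methylbenzoyl]oxy}-6-methylbenzoyl chloride | COc1c(OCc2ccccc2)cc(C)c(C(=O)Oc2cc(C)c(C(=O)Cl)c(OCc3ccccc3)c2)c1OC | intermediate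
32 | benzyl 4-{[2-(benzyloxy)-4-{[4-(benzyloxy)-2,3-dimethoxy-6-methylbenzoyl]oxy}-6-methylbenzoyl]oxy}-2-hydroxy-6-methylbenzoate | COc1c(OCc2ccccc2)cc(C)c(C(=O)Oc2cc(C)c(C(=O)Oc3cc(C)c(C(=O)OCc4ccccc4)c(O)c3)c(OCc3ccccc3)c2)c1OC | intermediate
33 | 2-hydroxy-4-({2-hydroxy-4-[(4-hydroxy-2,3-dimethoxy-6-methylbenzoyl)oxy]-6-methylbenzoyl}oxy)-6-methylbenzoic acid (CNP0319613.0) | COc1c(O)cc(C)c(C(=O)Oc2cc(C)c(C(=O)Oc3cc(C)c(C(=O)O)c(O)c3)c(O)c2)c1OC | target

## Step count and least certain steps

Total step count: 14. Longest linear sequence: 8 steps (steps 6, 7, 8, 10, 11, 12, 13 and 14, from 18 to 33).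

Step 4 (key step). The likely failure modes are:
- light-induced isomerisation of the C2=C3 double bond, after which the ester carbonyl, now cis, can capture the ketene;
- dimerisation of the ketene or O-acylation of product by it;
- dipolar cycloaddition of the diazo group of one molecule to the electron-poor double bond of another;
- a reluctant six-electron closure, because the ketene carries silicon.

Fallback: ring C is not constructed. The fallback sets out from 24, whose carboxylate is benzylated selectively with benzyl bromide and KHCO3 in DMF at room temperature, and it rejoins the route at 17. No new compound is made (F0).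

Step 2. The lithium enolate or the amide base may add in conjugate fashion to the doubly activated double bond of 3, leading to oligomers, or deprotonation may occur at the C3 methyl group. Fallback from 3 to 6 without a strong base: soft enolisation with Me3SiOTf and Et3N should give benzyl (2E)-3-methyl-4-(trimethylsilyloxy)penta-2,4-dienoate F1. N-Bromosuccinimide should convert it into benzyl (2E)-5-bromo-3-methyl-4-oxopent-2-enoate F2. N,N'-Ditosylhydrazine and DBU should then turn the bromomethyl ketone into 6 by N-alkylation and double loss of sulfinate.

Step 8. Metalation at the hindered position between methoxy and methyl may be incomplete, or it may stray to the methyl group or to the position beside the silyloxy group, with migration of silicon from oxygen to carbon. Fallback from 21 to 23: N-bromosuccinimide in MeCN should brominate para to the silyloxy group, since the other free position is screened by the triisopropylsilyl group, to give (4-bromo-2,3-dimethoxy-5-methylphenoxy)triisopropylsilane F3. Bromine–lithium exchange with n-BuLi at −78 °C then generates 22 at a defined position, and carboxylation returns to 23.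

Step 11. Fluoride or the phenoxides may cleave or transacylate the aryl ester between rings A and B, or benzylation of the chelated hydroxyl may be incomplete. Fallback from 27 to 29 in two neutral operations: Bu4NF buffered with AcOH gives 28, which is isolated, and a double Mitsunobu benzylation (BnOH, PPh3, diisopropyl azodicarboxylate) gives 29. No new compound is made (F0).

Step 13. Acylation by the di-ortho-substituted chloride may be sluggish, and forcing it may lead to acylation of the chelated hydroxyl or to acyl exchange. Fallback from 30 and 17 to 32: direct condensation with trifluoroacetic anhydride in toluene, which activates 30 as a mixed anhydride that transfers an acylium-type acyl group without base and without the acid chloride. No new compound is made (F0).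

## Further compounds

F1 | step 2 | benzyl (2E)-3-methyl-4-(trimethylsilyloxy)penta-2,4-dienoate | C=C(O[Si](C)(C)C)/C(C)=C/C(=O)OCc1ccccc1
F2 | step 2 | benzyl (2E)-5-bromo-3-methyl-4-oxopent-2-enoate | O=C(CBr)/C(C)=C/C(=O)OCc1ccccc1
F3 | step 8 | (4-bromo-2,3-dimethoxy-5-methylphenoxy)triisopropylsilane | COc1c(Br)c(C)cc(O[Si](C(C)C)(C(C)C)C(C)C)c1OC
F0 | step 4 | none | none
F0 | step 11 | none | none
F0 | step 13 | none | none
A1 | alternative 1 | 2,3-dimethoxy-6-methyl-4-(triisopropylsilyloxy)benzoic acid | COc1c(O[Si](C(C)C)(C(C)C)C(C)C)cc(C)c(C(=O)O)c1OC
A2 | alternative 1 | (5-chloro-2,3-dimethoxyphenoxy)triisopropylsilane | COc1cc(Cl)cc(O[Si](C(C)C)(C(C)C)C(C)C)c1OC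
A3 | alternative 1 | 3,4-dimethoxy-5-(triisopropylsilyloxy)benzyne | COC1=C(OC)C(O[Si](C(C)C)(C(C)C)C(C)C)=CC#C1
A4 | alternative 2 | methyl 3-methoxy-6-methyl-2,4-dioxocyclohexane-1-carboxylate (mixture of stereoisomers and enol forms) | COC1C(=O)CC(C)C(C(=O)OC)C1=O
A5 | alternative 2 | methyl 4-methoxy-3-oxobutanoate | COCC(=O)CC(=O)OC
A6 | alternative 2 | methyl (E)-but-2-enoate | C/C=C/C(=O)OC
A7 | alternative 2 | methyl 2,4-dihydroxy-3-methoxy-6-methylbenzoate | COc1c(O)cc(C)c(C(=O)OC)c1O
A8 | alternative 3 | benzyl 2-(benzyloxy)-4-[(2,4-dihydroxy-6-methylbenzoyl)oxy]-6-methylbenzoate | Cc1cc(O)cc(O)c1C(=O)Oc1cc(C)c(C(=O)OCc2ccccc2)c(OCc2ccccc2)c1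
A9 | alternative 3 | 1,3-bis(trimethylsilyloxy)cyclohexa-1,3-diene | C[Si](C)(C)OC1=CC(O[Si](C)(C)C)=CCC1
A10 | alternative 3 | benzyl 2-(benzyloxy)-4-(but-2-ynoyloxy)-6-methylbenzoate | CC#CC(=O)Oc1cc(C)c(C(=O)OCc2ccccc2)c(OCc2ccccc2)c1
A11 | alternative 3 | 3-(benzyloxy)-4-(benzyloxycarbonyl)-5-methylphenyl 3-methyl-1,5-bis(trimethylsilyloxy)bicyclo[2.2.2]octa-2,5-diene-2-carboxylate (racemic) | C[Si](C)(C)OC1=CC2(O[Si](C)(C)C)CCC1C(C)=C2C(=O)Oc1cc(C)c(C(=O)OCc2ccccc2)c(OCc2ccccc2)c1
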